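**Plan**

- Retrosynthetic cuts: first the C3 ester C–O bond to one danshensu unit. C3=C4 then goes back to a C3 tertiary alcohol. C1–ring C and C2–C3 are cut together, and last C8a–C1 (Heck) and C4a–C4 (epoxide opening) on ring A.
- Enabling feature: in ring B (C1, C2, C3, C4, C4a, C8a), C1 bears an aryl β to the C2 carboxyl, and the C3=C4 cinnamate is the dehydrated aldol of a benzylic C3 ketone. Ring B therefore unfolds into an enoate arm (C1, C2) and a 2-oxoalkyl arm (C4, C3), ortho to each other on catechol ring A.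
- The C3 carboxyl passes through the ring closure at the aldehyde level, as a diethyl acetal. An arylpyruvate ester would rest as an acidic enol, and its keto form would itself be arylated by aryl–rhodium. The C2 carboxyl carries its danshensu ester from the start, so no ring B ester is ever hydrolysed.
- Forward order: one bromide from 4-bromocatechol supplies ring C (as boronic acid) and ring A. Both arms go onto ring A, and ring B closes in the arylation–aldol cascade. Syn-dehydration, oxidation of C3–CHO, the second esterification and one acid deprotection follow.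
- Stereochemistry: C1 comes from the chiral diene on rhodium. C2 and the transient C3 are relayed through the closed aldol transition state. Both side-chain centres come from (R)-danshensu.

Key step: step 10

Conventions: Ar = 2,2-dimethyl-1,3-benzodioxol-5-yl. Dan = (2R)-1-tert-butoxy-3-(2,2-dimethyl-1,3-benzodioxol-5-yl)-1-oxopropan-2-yl. Ring B keeps the dihydronaphthalene numbering of the target throughout.

Assumption: the (1S,4S) antipode of the diene is taken to arylate the Si face of C1, by the usual quadrant picture for (E)-enoates; if the sense is the reverse, the equally available (1R,4R) antipode is used and nothing else changes.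

**Step 1**
Reactants: 1 4-bromocatechol
Product: 2 5-bromo-2,2-dimethyl-1,3-benzodioxole
Conditions: 2,2-dimethoxypropane, TsOH·H2O (cat.), toluene, reflux, MeOH removed over 4 Å molecular sieves
Reagents that add atoms: 2,2-dimethoxypropane COC(C)(C)OC
Why: Acid-catalysed transketalisation of a catechol, driven by removal of methanol, gives the benzodioxole, a protecting group that withstands organometallics, palladium and base and falls to acid at the end.

**Step 2**
Reactants: 2 5-bromo-2,2-dimethyl-1,3-benzodioxole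
Product: 5 (2,2-dimethyl-1,3-benzodioxol-5-yl)boronic acid, via aryllithium 3 (not isolated), via lithium aryltriisopropoxyborate 4 (not isolated)
Conditions: n-BuLi, THF, −78 °C; B(OiPr)3, −78 °C to rt; 1 M HCl, 0 °C
Reagents that add atoms: triisopropyl borate CC(C)OB(OC(C)C)OC(C)C; water O
Why: Bromine–lithium exchange, borylation with a trialkyl borate and brief hydrolysis is the standard route to electron-rich arylboronic acids, and the ketal is inert to butyllithium.

**Step 3**
Reactants: 2 5-bromo-2,2-dimethyl-1,3-benzodioxole; 6 2-(diethoxymethyl)oxirane (racemic glycidaldehyde diethyl acetal)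
Product: 8 1-Ar-3,3-diethoxypropan-2-ol (racemic), via arylmagnesium bromide 7 (not isolated)
Conditions: Mg, THF, 40 °C; CuBr·SMe2 (10 mol %), 6, −30 to 0 °C; aq. NH4Cl
Reagents that add atoms: none
Why: Copper-catalysed SN2 opening of a terminal epoxide by an aryl Grignard reagent occurs at the unhindered CH2 terminus and lays down C4, C3 and the masked C3 carboxyl carbon at once; the racemic carbinol centre is erased in step 9.

**Step 4**
Reactants: 8 1-Ar-3,3-diethoxypropan-2-ol
Product: 9 1-(6-bromo-2,2-dimethyl-1,3-benzodioxol-5-yl)-3,3-diethoxypropan-2-ol (racemic)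
Conditions: NBS, MeCN, 0 °C to rt, dark
Reagents that add atoms: N-bromosuccinimide O=C1CCC(=O)N1Br
Why: Electrophilic aromatic bromination of a 4-alkylcatechol ether goes para to a ring oxygen and ortho to the alkyl chain, the only unhindered activated position, which is the future C8a.

**Step 5**
Reactants: 10 (R)-3-(3,4-dihydroxyphenyl)lactic acid (danshensu)
Product: 12 (R)-3-Ar-2-hydroxypropanoic acid, via bis-acetonide dioxolanone 11 (not isolated)
Conditions: 2,2-dimethoxypropane (excess), TsOH·H2O (cat.), toluene, 90 °C, 4 Å molecular sieves, N2; concentrate; LiOH, THF/H2O, 0 °C; 1 M HCl to pH 3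
Reagents that add atoms: 2,2-dimethoxypropane COC(C)(C)OC; lithium hydroxide [Li+].[OH-]
Why: Transketalisation protects the catechol and ties the hydroxy acid up as dioxolanone 11 in one pass, and saponification then opens only that activated acyl–oxygen bond (and any methyl ester formed alongside) without touching the aryl ketal or the stereocentre.

**Step 6**
Reactants: 12 (R)-3-Ar-2-hydroxypropanoic acid
Product: 13 tert-butyl (R)-3-Ar-2-hydroxypropanoate (Dan–OH)
Conditions: Cl3CC(=NH)OtBu, CH2Cl2/cyclohexane, rt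
Reagents that add atoms: tert-butyl 2,2,2-trichloroacetimidate CC(C)(C)OC(=N)C(Cl)(Cl)Cl
Why: Trichloroacetimidate alkylation is catalysed by the carboxylic acid itself, so the tert-butyl ester forms while the secondary alcohol, which would need a Lewis acid, stays free.

**Step 7**
Reactants: 13 tert-butyl (R)-3-Ar-2-hydroxypropanoate; 14 acryloyl chloride
Product: 15 Dan acrylate
Conditions: Et3N, CH2Cl2, −20 to 0 °C
Reagents that add atoms: none
Why: O-acylation of a secondary α-hydroxy ester with an acid chloride and a tertiary amine is routine and leaves the C–O bond at the stereocentre intact.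

**Step 8**
Reactants: 9 1-(6-bromo-2,2-dimethyl-1,3-benzodioxol-5-yl)-3,3-diethoxypropan-2-ol; 15 Dan acrylate
Product: 16 Dan (E)-3-[6-(3,3-diethoxy-2-hydroxypropyl)-2,2-dimethyl-1,3-benzodioxol-5-yl]acrylate (both carbinol epimers)
Conditions: Pd(OAc)2 (5 mol %), P(o-tol)3 (12 mol %), Et3N, DMF, 100 °C
Reagents that add atoms: none
Why: Mizoroki–Heck coupling of an aryl bromide with an acrylate forms C8a–C1 and gives the (E)-cinnamate through syn insertion and syn β-hydride elimination, as is well established for 2-alkyl-4,5-dialkoxybromobenzenes.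

**Step 9**
Reactants: 16 Dan (E)-3-[6-(3,3-diethoxy-2-hydroxypropyl)-2,2-dimethyl-1,3-benzodioxol-5-yl]acrylate
Product: 17 Dan (E)-3-[6-(3,3-diethoxy-2-oxopropyl)-2,2-dimethyl-1,3-benzodioxol-5-yl]acrylate
Conditions: Dess–Martin periodinane, CH2Cl2, 0 °C to rt
Reagents that add atoms: none
Why: Dess–Martin oxidation of the secondary alcohol runs under near-neutral conditions that spare the acetal, the ketals, the enoate and the α-acyloxy ester centre, and it merges both carbinol epimers into one ketone.

**Step 10**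
Reactants: 17 Dan (E)-3-[6-(3,3-diethoxy-2-oxopropyl)-2,2-dimethyl-1,3-benzodioxol-5-yl]acrylate; 5 (2,2-dimethyl-1,3-benzodioxol-5-yl)boronic acid
Product: 19 Dan (1R,2S,3R)-1-Ar-3-(diethoxymethyl)-3-hydroxy-6,7-(isopropylidenedioxy)-1,2,3,4-tetrahydronaphthalene-2-carboxylate, via rhodium enolate 18 (not isolated)
Conditions: 5 (2 equiv), [RhCl(C2H4)2]2 (2.5 mol %), (1S,4S)-2,5-diphenylbicyclo[2.2.2]octa-2,5-diene (5.5 mol %), KOH (10 mol %), H2O (5 equiv), 1,4-dioxane, 50 °C
Reagents that add atoms: none
Why: Proposed new method: boron-to-rhodium transmetalation gives a diene-bound aryl–rhodium species (monovalent rhodium) that inserts the C1=C2 bond of the enoate, which puts ring C on C1 and leaves the oxa-π-allyl rhodium enolate 18 at C2; 18 adds to the C3 ketone, and water cleaves the rhodium alkoxide to 19 and hydroxo-rhodium. The closest known reaction types are the rhodium-catalysed conjugate arylation–aldol cyclisation of enone–ketones with arylboronic acids and the diene–rhodium conjugate arylation of cinnamate esters; what is new is an ester-derived rhodium enolate as aldol donor toward a dialkoxymethyl ketone. Ring B closes by a 6-(enolexo)-exo-trig aldol addition that forms C2–C3. C1 (R) is set by the chiral diene, which lets the aryl migrate only to the Si face of C1; C2 (S) is set by allylic 1,3-strain in the (Z)-enolate, which turns H1 into the enolate plane so that the tethered ketone meets C2 on the side away from ring C (aryl and ester trans); C3 (R) is set by the chair-like transition state in which rhodium bridges the enolate and ketone oxygens, which places the hydroxyl cis to the C2 ester. Two selectivities are needed, alkene insertion before carbonyl addition and aldol before protonation: the first is secured because the ketone is flanked by an acetal instead of an ester, so it is neither a chelating activated carbonyl of the kind aryl–rhodium attacks nor an acidic enol, and the second because the rigid ortho-phenylene tether holds this inductively activated ketone within reach of C2 while water is kept to five equivalents. The remote (R)-configured ester turns any minor C1 epimer into a separable diastereomer.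

**Step 11**
Reactants: 19 Dan (1R,2S,3R)-1-Ar-3-(diethoxymethyl)-3-hydroxy-6,7-(isopropylidenedioxy)-1,2,3,4-tetrahydronaphthalene-2-carboxylate
Product: 22 Dan (1R,2S)-1-Ar-3-formyl-6,7-(isopropylidenedioxy)-1,2-dihydronaphthalene-2-carboxylate, via C3 sulfamate 20 (not isolated), via unsaturated acetal 21 (not isolated)
Conditions: Burgess reagent (MeO2CN−SO2N+Et3), toluene, 70 °C; then 1 M HCl/THF (1:4), 0 °C to rt
Reagents that add atoms: water O
Why: Burgess dehydration goes through sulfamate 20 by a concerted syn (Ei) elimination, and since only C4 carries a hydrogen cis to the C3 oxygen (H2 is trans) and ionisation next to the acetal is disfavoured, the alkene forms at C3=C4; the allylic acetal 21, whose oxocarbenium ion is conjugated with ring A, then hydrolyses in dilute acid that leaves the aryl ketals and the tert-butyl ester alone.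

**Step 12**
Reactants: 22 Dan (1R,2S)-1-Ar-3-formyl-6,7-(isopropylidenedioxy)-1,2-dihydronaphthalene-2-carboxylate
Product: 23 (1R,2S)-1-Ar-2-(Dan-oxycarbonyl)-6,7-(isopropylidenedioxy)-1,2-dihydronaphthalene-3-carboxylic acid
Conditions: NaClO2, NaH2PO4, 2-methyl-2-butene (excess), t-BuOH/THF/H2O, 0 °C to rt
Reagents that add atoms: sodium chlorite [Na+].[O-]Cl=O
Why: Pinnick oxidation converts α,β-unsaturated aldehydes into acids at about pH 4 without moving the double bond or epimerising C2, and the alkene scavenger removes hypochlorous acid before it can chlorinate the electron-rich rings.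

**Step 13**
Reactants: 23 (1R,2S)-1-Ar-2-(Dan-oxycarbonyl)-6,7-(isopropylidenedioxy)-1,2-dihydronaphthalene-3-carboxylic acid; 13 tert-butyl (R)-3-Ar-2-hydroxypropanoate
Product: 24 bis-Dan (1R,2S)-1-Ar-6,7-(isopropylidenedioxy)-1,2-dihydronaphthalene-2,3-dicarboxylate (fully protected rabdosiin)
Conditions: EDC·HCl, DMAP (cat.), CH2Cl2, 0 °C to rt
Reagents that add atoms: none
Why: Steglich esterification of a cinnamic-type acid with an α-hydroxy ester is well precedented; the activated C3 carboxyl has no α-hydrogen, the epimerisable C2 carboxyl is never activated, and the carbinol C–O bond is not broken.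

**Step 14**
Reactants: 24 bis-Dan (1R,2S)-1-Ar-6,7-(isopropylidenedioxy)-1,2-dihydronaphthalene-2,3-dicarboxylate
Product: 25 rabdosiin
Conditions: TFA/H2O (9:1), 0 °C to rt, argon; reversed-phase chromatography
Reagents that add atoms: none
Why: Acidolysis cleaves both tert-butyl esters by alkyl–oxygen fission and hydrolyses the four aryl ketals in one operation, while the secondary alkyl esters, the electron-poor C3=C4 bond and all four stereocentres are stable to this non-nucleophilic acid.

**Compound list**

1 | 4-bromocatechol | Oc1ccc(Br)cc1O | starting material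
2 | 5-bromo-2,2-dimethyl-1,3-benzodioxole | CC1(C)Oc2ccc(Br)cc2O1 | intermediate
3 | (2,2-dimethyl-1,3-benzodioxol-5-yl)lithium | [Li]c1ccc2OC(C)(C)Oc2c1 | intermediate (not isolated)
4 | lithium aryltriisopropoxyborate | [Li+].CC(C)O[B-](OC(C)C)(OC(C)C)c1ccc2OC(C)(C)Oc2c1 | intermediate (not isolated)
5 | (2,2-dimethyl-1,3-benzodioxol-5-yl)boronic acid | OB(O)c1ccc2OC(C)(C)Oc2c1 | intermediate
6 | 2-(diethoxymethyl)oxirane, racemic | CCOC(OCC)C1CO1 | starting material
7 | (2,2-dimethyl-1,3-benzodioxol-5-yl)magnesium bromide | Br[Mg]c1ccc2OC(C)(C)Oc2c1 | intermediate (not isolated)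
8 | 1-Ar-3,3-diethoxypropan-2-ol, racemic | CCOC(OCC)C(O)Cc1ccc2OC(C)(C)Oc2c1 | intermediate
9 | 1-(6-bromo-2,2-dimethyl-1,3-benzodioxol-5-yl)-3,3-diethoxypropan-2-ol, racemic | CCOC(OCC)C(O)Cc1cc2OC(C)(C)Oc2cc1Br | intermediate
10 | (R)-3-(3,4-dihydroxyphenyl)lactic acid (danshensu) | O[C@H](Cc1ccc(O)c(O)c1)C(=O)O | starting material
11 | (5R)-5-(Ar-methyl)-2,2-dimethyl-1,3-dioxolan-4-one | CC1(C)OC(=O)[C@@H](Cc2ccc3OC(C)(C)Oc3c2)O1 | intermediate (not isolated)
12 | (R)-3-Ar-2-hydroxypropanoic acid | O[C@H](Cc1ccc2OC(C)(C)Oc2c1)C(=O)O | intermediate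
13 | tert-butyl (R)-3-Ar-2-hydroxypropanoate (Dan–OH) | O[C@H](Cc1ccc2OC(C)(C)Oc2c1)C(=O)OC(C)(C)C | intermediate
14 | acryloyl chloride | C=CC(=O)Cl | starting material
15 | Dan acrylate | C=CC(=O)O[C@H](Cc1ccc2OC(C)(C)Oc2c1)C(=O)OC(C)(C)C | intermediate
16 | Dan (E)-3-[6-(3,3-diethoxy-2-hydroxypropyl)-2,2-dimethyl-1,3-benzodioxol-5-yl]acrylate, both carbinol epimers | CCOC(OCC)C(O)Cc1cc2OC(C)(C)Oc2cc1/C=C/C(=O)O[C@H](Cc1ccc2OC(C)(C)Oc2c1)C(=O)OC(C)(C)C | intermediate
17 | Dan (E)-3-[6-(3,3-diethoxy-2-oxopropyl)-2,2-dimethyl-1,3-benzodioxol-5-yl]acrylate (key-step precursor) | CCOC(OCC)C(=O)Cc1cc2OC(C)(C)Oc2cc1/C=C/C(=O)O[C@H](Cc1ccc2OC(C)(C)Oc2c1)C(=O)OC(C)(C)C | intermediate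
18 | (Z)-rhodium enolate after aryl transfer to C1, drawn O-bound, diene ligand omitted | CCOC(OCC)C(=O)Cc1cc2OC(C)(C)Oc2cc1[C@@H](c1ccc2OC(C)(C)Oc2c1)/C=C(\O[Rh])O[C@H](Cc1ccc2OC(C)(C)Oc2c1)C(=O)OC(C)(C)C | intermediate (not isolated)
19 | Dan (1R,2S,3R)-1-Ar-3-(diethoxymethyl)-3-hydroxy-6,7-(isopropylidenedioxy)-1,2,3,4-tetrahydronaphthalene-2-carboxylate (key-step product) | CCOC(OCC)[C@@]1(O)Cc2cc3OC(C)(C)Oc3cc2[C@@H](c2ccc3OC(C)(C)Oc3c2)[C@@H]1C(=O)O[C@H](Cc1ccc2OC(C)(C)Oc2c1)C(=O)OC(C)(C)C | intermediate
20 | C3 O-(methoxycarbonylsulfamoyl) ester of 19 | CCOC(OCC)[C@@]1(OS(=O)(=O)NC(=O)OC)Cc2cc3OC(C)(C)Oc3cc2[C@@H](c2ccc3OC(C)(C)Oc3c2)[C@@H]1C(=O)O[C@H](Cc1ccc2OC(C)(C)Oc2c1)C(=O)OC(C)(C)C | intermediate (not isolated)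
21 | Dan (1R,2S)-1-Ar-3-(diethoxymethyl)-6,7-(isopropylidenedioxy)-1,2-dihydronaphthalene-2-carboxylate | CCOC(OCC)C1=Cc2cc3OC(C)(C)Oc3cc2[C@@H](c2ccc3OC(C)(C)Oc3c2)[C@@H]1C(=O)O[C@H](Cc1ccc2OC(C)(C)Oc2c1)C(=O)OC(C)(C)C | intermediate (not isolated)
22 | Dan (1R,2S)-1-Ar-3-formyl-6,7-(isopropylidenedioxy)-1,2-dihydronaphthalene-2-carboxylate | O=CC1=Cc2cc3OC(C)(C)Oc3cc2[C@@H](c2ccc3OC(C)(C)Oc3c2)[C@@H]1C(=O)O[C@H](Cc1ccc2OC(C)(C)Oc2c1)C(=O)OC(C)(C)C | intermediate
23 | (1R,2S)-1-Ar-2-(Dan-oxycarbonyl)-6,7-(isopropylidenedioxy)-1,2-dihydronaphthalene-3-carboxylic acid | OC(=O)C1=Cc2cc3OC(C)(C)Oc3cc2[C@@H](c2ccc3OC(C)(C)Oc3c2)[C@@H]1C(=O)O[C@H](Cc1ccc2OC(C)(C)Oc2c1)C(=O)OC(C)(C)C | intermediate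
24 | bis-Dan (1R,2S)-1-Ar-6,7-(isopropylidenedioxy)-1,2-dihydronaphthalene-2,3-dicarboxylate | O=C(O[C@H](Cc1ccc2OC(C)(C)Oc2c1)C(=O)OC(C)(C)C)C1=Cc2cc3OC(C)(C)Oc3cc2[C@@H](c2ccc3OC(C)(C)Oc3c2)[C@@H]1C(=O)O[C@H](Cc1ccc2OC(C)(C)Oc2c1)C(=O)OC(C)(C)C | intermediate
25 | rabdosiin | O=C(O[C@H](Cc1ccc(O)c(O)c1)C(=O)O)C1=Cc2cc(O)c(O)cc2[C@@H](c2ccc(O)c(O)c2)[C@@H]1C(=O)O[C@H](Cc1ccc(O)c(O)c1)C(=O)O | target

**Step count**

Total step count: 14.

Longest linear sequence: 10 steps (steps 1, 3, 4, 8, 9, 10, 11, 12, 13, 14 from 1). The line from 10 through steps 5, 6, 7, 8 to 14 is equally long.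

**Steps most likely to fail**

**Step 10 (arylation–aldol cascade).**
- Risk: protonation of the rhodium enolate may outrun ring closure. Insertion at the ortho-substituted cinnamate may also stall while the boronic acid is lost to protodeboronation.
- Fallback: hydride takes the place of aryl as the conjugate nucleophile, so the same C2 enolate arises by known copper hydride chemistry in an aprotic medium. The fallback sets out from 16. A second Mizoroki–Heck arylation with bromide 2 (Pd(OAc)2, P(o-tol)3, Et3N, DMF, 120 °C) gives, by syn insertion and syn elimination, the (Z)-3,3-diarylacrylate F1, with ring A cis to the ester carbonyl. Dess–Martin oxidation gives the keto enoate F2. A copper hydride reductive aldol cyclisation follows (Cu(OAc)2·H2O, the DTBM-SEGPHOS antipode that delivers hydride to the face of C1 giving 1R, (EtO)2MeSiH, toluene, 0 °C). It adds hydride to C1 and closes C2–C3 through the same chelated chair, to give the C3 silyl ether F3. Et3N·3HF frees the alcohol, and the route is rejoined at 19.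

**Step 11 (syn-dehydration).**
- Risk: sulfamate formation may be sluggish at the crowded tertiary alcohol. Ring B may open by retro-aldol on heating, and regiocontrol is lost if the sulfamate ionises.
- Fallback: the one-pot sulfamate chemistry is replaced by an isolable thiocarbonyl ester, made by neutral acyl transfer, and a separate Chugaev-type pyrolysis. The fallback sets out from 19. Phenyl chlorothionoformate, pyridine and DMAP in CH2Cl2 give the O-phenyl thionocarbonate F4. In toluene at 110 °C, F4 fragments through a six-membered cyclic syn transition state that again reaches only a C4 hydrogen. This delivers 21, where the route is rejoined (acid hydrolysis to 22 as in the second half of step 11).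

**Step 8 (Heck coupling).**
- Risk: oxidative addition of zerovalent palladium into the electron-rich, ortho-substituted C–Br bond may be slow. Acrylate 15 may be lost to oligomerisation, and the free hydroxyl may close onto the new enoate by oxa-Michael addition at 100 °C.
- Fallback: C1=C2 is formed by olefination in place of C8a–C1 by cross-coupling. The fallback sets out from 9 and 13. Bromine–lithium exchange on 9 (n-BuLi, 2.1 equiv, THF, −78 °C) and DMF give the hydroxy aldehyde F5, which is in equilibrium with its lactol. Alcohol 13 is esterified with diethylphosphonoacetic acid (EDC·HCl, DMAP, CH2Cl2) to the phosphonoacetate F6. A Horner–Wadsworth–Emmons reaction under LiCl/iPr2NEt in MeCN at rt joins F5 and F6 to the (E)-enoate, and the route is rejoined at 16.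

**Further compounds**

F1 | step 10 | Dan (Z)-3-Ar-3-[6-(3,3-diethoxy-2-hydroxypropyl)-2,2-dimethyl-1,3-benzodioxol-5-yl]acrylate | CCOC(OCC)C(O)Cc1cc2OC(C)(C)Oc2cc1/C(c1ccc2OC(C)(C)Oc2c1)=C\C(=O)O[C@H](Cc1ccc2OC(C)(C)Oc2c1)C(=O)OC(C)(C)C
F2 | step 10 | Dan (Z)-3-Ar-3-[6-(3,3-diethoxy-2-oxopropyl)-2,2-dimethyl-1,3-benzodioxol-5-yl]acrylate | CCOC(OCC)C(=O)Cc1cc2OC(C)(C)Oc2cc1/C(c1ccc2OC(C)(C)Oc2c1)=C\C(=O)O[C@H](Cc1ccc2OC(C)(C)Oc2c1)C(=O)OC(C)(C)C
F3 | step 10 | C3 O-[diethoxy(methyl)silyl] ether of 19 | CCOC(OCC)[C@@]1(O[Si](C)(OCC)OCC)Cc2cc3OC(C)(C)Oc3cc2[C@@H](c2ccc3OC(C)(C)Oc3c2)[C@@H]1C(=O)O[C@H](Cc1ccc2OC(C)(C)Oc2c1)C(=O)OC(C)(C)C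
F4 | step 11 | C3 O-phenyl thionocarbonate of 19 | CCOC(OCC)[C@@]1(OC(=S)Oc2ccccc2)Cc2cc3OC(C)(C)Oc3cc2[C@@H](c2ccc3OC(C)(C)Oc3c2)[C@@H]1C(=O)O[C@H](Cc1ccc2OC(C)(C)Oc2c1)C(=O)OC(C)(C)C
F5 | step 8 | 6-(3,3-diethoxy-2-hydroxypropyl)-2,2-dimethyl-1,3-benzodioxole-5-carbaldehyde, racemic | CCOC(OCC)C(O)Cc1cc2OC(C)(C)Oc2cc1C=O
F6 | step 8 | Dan 2-(diethoxyphosphoryl)acetate | CCOP(=O)(OCC)CC(=O)O[C@H](Cc1ccc2OC(C)(C)Oc2c1)C(=O)OC(C)(C)C
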